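## Analysis of the target

- The target is a 3,4-dihydro-2H-chromene (O1, C2, C3, C4, arene C4a–C8a). Its C2–C3 bond is shared with a ten-membered carbocycle that runs C3, C1′H2, C2′H2, C3′(=CH2), C4′H=C5′H (cis), C6′H[C(CH3)2OH], C7′H2, C8′H2, C2. The arene is a fully substituted phloroglucinol with formyl groups at C6 and C8 and hydroxyls at C5 and C7.
- There are four stereocentres: C2 (R, quaternary, bearing O1, CH3 and C8′), C3 (S), C4 (R, isobutyl) and C6′ (R).
- The C2 methyl group, the C3–C1′ bond and the C4 isobutyl group lie on one face of the pyran ring, so the ten-membered ring is trans-fused. C6′ is separated from this triad by two methylene groups and has to be set independently.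
- Sensitive groups are the 2-substituted cis-1,3-diene with its exocyclic methylene, the tertiary alcohol beside an allylic methine, the tertiary alkyl aryl ether O1–C2, and two aryl aldehydes hydrogen-bonded to acidic phenols.
- The difficulties are the medium ring and the quaternary C2, whose two carbon arms (CH3 and C8′H2) are sterically alike, so C2 must be set by reagent control and C3 and C4 related to it. C4 carries no heteroatom through which its configuration could be relayed.
- The strategy rests on one feature: C3′ is an sp2 carbon of the diene bonded to the sp3 carbon C2′, and C2′ lies two atoms from C3. The C2′–C3′ bond can therefore be made from a vinyl group on C3 (as a primary alkylborane) and the enol triflate of a cis methyl enone, closing the ring away from all four stereocentres.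

## Retrosynthetic reasoning

**33 ⇐ 32 ⇐ 31 ⇐ 30 (unmasking).** The O–Si bond at the C6′ carbinol, the two aryl O–CH3 bonds and the four acetal C–O bonds are cut. The free dialdehyde-diphenol would quench organometallics, the borane and the palladium step, and the tertiary alcohol would be triflated or ionised. Acetals are removed first so that the formyl groups can direct the demethylation; the silyl ether goes last so that the tertiary alcohol is shielded from the Lewis acid.

**30 ⇐ 28 via 29 (key disconnection, C2′–C3′).** This is the only ring bond that joins an sp3 carbon to an sp2 carbon whose partners are both simple to make: the sp2 carbon as the enol triflate of a methyl ketone, the sp3 carbon from a terminal alkene by anti-Markovnikov hydroboration. The bond is remote from C2, C3, C4 and C6′, and the cis C4′=C5′ bond is fixed beforehand. Cutting C3–C1′ or C2–C8′ instead would create a stereocentre during macrocyclisation. The forward step needs site-selective hydroboration of the C3 vinyl group and intramolecular coupling at high dilution.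

**28 ⇐ 26 ⇐ 25 ⇐ 22 + 23 (dienyl triflate).** The C3′–O–S bond is cut back to the methyl ketone 26 (kinetic enolisation at the methyl group gives the exocyclic methylene). The cis C4′=C5′ bond comes from the alkyne of 25 by syn semi-hydrogenation. The C3′–C4′ bond comes from acylation of the terminal alkyne of 22 with the amide 23.

**22 ⇐ 21 ⇐ 20 ⇐ 19 (C5′–C6′ and the C6′ stereocentre).** The C5′–C6′ bond is cut to an acetylide and the trisubstituted epoxide 20; SN2 opening at the secondary carbon inverts C6′ and releases the tertiary alcohol in the same step. The epoxide comes from the trisubstituted alkene of 19 by reagent-controlled epoxidation, which is why C6′ can be set without help from the distant triad.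

**19 ⇐ 18 ⇐ 16 via 17 (O1–C8a).** The pyran is opened at the aryl C–O bond and not at O1–C2. Closing at the arene carbon leaves the C2–O bond of the original epoxide untouched, so C2 is carried with retention. The forward reaction is an intramolecular SNAr, which needs activation; the two formyl groups that the target requires stand ortho and para to the leaving fluoride in 16.

**16 ⇐ 14 ⇐ 13 (two aryl C–CHO bonds).** Only two arene positions are free in 13, so dibromination followed by halogen–metal exchange and formylation is unambiguous.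

**13 ⇐ 12 ⇐ 7 + 9 via 10 and 11 (C4–H and C4–aryl).** C4 is cut first at its C–H bond (hydride capture by a benzylic cation) and then at its aryl bond (addition of an aryl metal to ketone 7). With the hydrogen introduced last, the configuration of C4 is relayed from C3 by 1,3-allylic strain in the acyclic cation. Introducing the isobutyl group last would give the other epimer by the same model.

**7 ⇐ 6 ⇐ 5 ⇐ 4 ⇐ 3 (C4–isobutyl and oxidation level).** The C4–CH2 bond is cut to aldehyde 5 and an isobutyl organometallic. The aldehyde comes from the primary alcohol of diol 3; the tertiary hydroxyl is silylated so that no β-alkoxide can trigger retro-aldol cleavage.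

**3 ⇐ 2 ⇐ 1 (C3–vinyl, C2 and C3).** The C3–vinyl bond is cut to a vinyl copper reagent and epoxy alcohol 2; attack at the secondary epoxide carbon inverts C3 and leaves the C2–O bond intact. Asymmetric epoxidation of the E allylic alcohol 1 defines C2 and, through the alkene geometry, the cis relation of methyl and vinyl. Compound 1 supplies C4, C3, C2, its methyl, C8′, C7′, C6′ and the C(CH3)2 unit.

**9 ⇐ 8.** The aryl bromide comes from the commercial fluoroarene by electrophilic bromination.

## Alternatives that were turned down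

**Alternative 1: cycloaddition on a coumarin, then cleavage of the new cyclohexene.**
- Disconnection: the bond from C4 to the isobutyl methylene and the C3–C1′ bond, both formed at once across C3=C4 of 5,7-dimethoxycoumarin A1.
- Forward key step: a Diels–Alder reaction of A1 with isoprene A2 to the cis-fused lactone A3. Later cleavage of the methylcyclohexene leaves an acetonyl group on C4 and a formylmethyl group on C3.
- For it: the suprafacial addition guarantees the cis C3/C4 relation in one step. On this point it is stronger than the chosen route, which obtains the same relation by acyclic allylic-strain control (step 9). A1 and A2 are cheap.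
- Against it:
  - A1 is an electron-rich and therefore poor dienophile, so forcing conditions are needed.
  - A3 is racemic unless an asymmetric catalyst for this unactivated pair is found.
  - C2 is still a lactone carbonyl. It must receive both a methyl group and the C8′ chain with control of a quaternary centre whose two arms are alike.
  - The acetonyl group needs one more carbon and deoxygenation to become isobutyl.
  - The ten-membered ring is not addressed.
- Comparison: the chosen route sets C2 and C3 absolutely in two steps (steps 1 and 2) and leaves the ring closure free of stereochemical duties.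

**Alternative 2: arene built on a lactone by double Claisen condensation.**
- Disconnection: two ring bonds of the arene.
- Forward key step: dimethyl 3-oxopentanedioate A4 condenses twice with the 3-methoxycarbonyl δ-lactone A5, once at the exocyclic ester and once at the lactone carbonyl, and gives the chroman diester A6 after loss of water.
- For it: the arene arrives with both one-carbon substituents at C6 and C8 and with free phenols. No bromination, formylation or aryl methyl ether cleavage is needed, so it is stronger than the chosen route in the endgame.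
- Against it:
  - A5 must already hold the C2–C3–C4 triad. The stereochemical problem is only moved to a substrate that lacks the aryl group from which the chosen route draws its benzylic cation.
  - The second condensation must add to a lactone carbonyl and keep the ring oxygen. Acyl substitution that expels the tertiary alkoxide and opens the ring is the expected competing path.
  - Two hindered, chelated esters must later be brought to the aldehyde level.
  - The silylalkyne chain on C3 implies a longer way to the ten-membered ring.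
- Comparison: the chosen route takes the arene from a commercial fluoroarene and closes the pyran by SNAr with retention at C2 (step 12).

Key step: step 20

## Route

Remark on the chemistry: locants O1–C8a refer to the chroman and C1′–C8′ to the other ring carbons as defined above. The target is taken as the (2R,3S,4R,6′R) isomer encoded by its SMILES, and bromination of 8 is assumed to occur ortho to fluorine.

Step 1
Reactants: 1 geraniol
Product: 2 [(2R,3R)-3-methyl-3-(4-methylpent-3-en-1-yl)oxiran-2-yl]methanol
Conditions: Ti(Oi-Pr)4 (5 mol%), D-(−)-diethyl tartrate (7 mol%), t-BuOOH, 4 Å molecular sieves, CH2Cl2, −20 °C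
Reagents that add atoms: tert-butyl hydroperoxide, CC(C)(C)OO
Why: Sharpless asymmetric epoxidation; only the allylic alkene is bound to titanium, and the D-tartrate ligand should deliver oxygen to the face that gives the (2R,3R) epoxide, which fixes the later C2 and, through the E geometry, prepares C3.

Step 2
Reactants: 2 [(2R,3R)-3-methyl-3-(4-methylpent-3-en-1-yl)oxiran-2-yl]methanol
Product: 3 (2S,3R)-2-ethenyl-3,7-dimethyloct-6-ene-1,3-diol
Conditions: CH2=CHMgBr (3.5 equiv), CuI (10 mol%), THF–Et2O, −30 → 0 °C; aq. NH4Cl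
Reagents that add atoms: vinylmagnesium bromide, C=C[Mg]Br
Why: Copper-catalysed Grignard opening of a 2,3-epoxy alcohol; SN2 attack at the secondary carbon (the quaternary carbon is blocked) inverts the later C3 and leaves the C–O bond of the later C2 intact, so methyl and vinyl end up cis in the chroman.

Step 3
Reactants: 3 (2S,3R)-2-ethenyl-3,7-dimethyloct-6-ene-1,3-diol
Product: 4 (2S,3R)-2-ethenyl-3,7-dimethyl-1,3-bis(triethylsilyloxy)oct-6-ene
Conditions: Et3SiOTf (2.4 equiv), 2,6-lutidine, CH2Cl2, −78 → 0 °C
Reagents that add atoms: triethylsilyl trifluoromethanesulfonate, CC[Si](CC)(CC)OS(=O)(=O)C(F)(F)F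
Why: A silyl triflate with a hindered pyridine base silylates both the primary and the hindered tertiary hydroxyl; the tertiary ether later prevents retro-aldol cleavage.

Step 4
Reactants: 4 (2S,3R)-2-ethenyl-3,7-dimethyl-1,3-bis(triethylsilyloxy)oct-6-ene
Product: 5 (2R,3R)-2-ethenyl-3,7-dimethyl-3-(triethylsilyloxy)oct-6-enal
Conditions: (COCl)2, DMSO, CH2Cl2, −78 → −40 °C; Et3N, −78 → −20 °C
Reagents that add atoms: none
Why: Under Swern conditions a primary triethylsilyl ether is cleaved and oxidised in one operation while the tertiary silyl ether survives; low temperature and immediate use should keep the α-vinyl stereocentre from epimerising or moving into conjugation.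

Step 5
Reactants: 5 (2R,3R)-2-ethenyl-3,7-dimethyl-3-(triethylsilyloxy)oct-6-enal
Product: 6 (5S,6R)-5-ethenyl-2,6,10-trimethyl-6-(triethylsilyloxy)undec-9-en-4-ol (both C4 epimers)
Conditions: i-BuMgBr, Et2O, −78 °C; aq. NH4Cl
Reagents that add atoms: isobutylmagnesium bromide, CC(C)C[Mg]Br
Why: Grignard 1,2-addition to the aldehyde brings in the intact isobutyl group; the carbinol configuration is irrelevant because it is oxidised next.

Step 6
Reactants: 6 (5S,6R)-5-ethenyl-2,6,10-trimethyl-6-(triethylsilyloxy)undec-9-en-4-ol (both C4 epimers)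
Product: 7 (5R,6R)-5-ethenyl-2,6,10-trimethyl-6-(triethylsilyloxy)undec-9-en-4-one
Conditions: Dess–Martin periodinane, NaHCO3, CH2Cl2, 0 °C → rt
Reagents that add atoms: none
Why: Dess–Martin oxidation under buffered, non-basic conditions is chosen so that the β,γ-unsaturated ketone is not enolised.

Step 7
Reactants: 8 1-fluoro-3,5-dimethoxybenzene
Product: 9 2-bromo-1-fluoro-3,5-dimethoxybenzene
Conditions: NBS (1.0 equiv), MeCN, 0 °C → rt
Reagents that add atoms: N-bromosuccinimide, O=C1CCC(=O)N1Br
Why: Electrophilic aromatic bromination; attack is expected para to one methoxy group and ortho to fluorine, since the position between the two methoxy groups is the more hindered one.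

Step 8
Reactants: 9 2-bromo-1-fluoro-3,5-dimethoxybenzene; 7 (5R,6R)-5-ethenyl-2,6,10-trimethyl-6-(triethylsilyloxy)undec-9-en-4-one
Product: 12 (5S,6R)-5-ethenyl-4-(2-fluoro-4,6-dimethoxyphenyl)-2,6,10-trimethyl-6-(triethylsilyloxy)undec-9-en-4-ol (both C4 epimers), via aryllithium 10 (not isolated), via arylcerium dichloride 11 (not isolated)
Conditions: 9, n-BuLi, THF, −78 °C; anhydrous CeCl3, −78 °C; then 7, −78 → −40 °C; aq. NH4Cl
Reagents that add atoms: none
Why: Bromine–lithium exchange, transmetalation to the weakly basic organocerium reagent and 1,2-addition to the enolisable α-branched ketone; the C4 epimers are of no consequence because this centre is ionised in the next step.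

Step 9
Reactants: 12 (5S,6R)-5-ethenyl-4-(2-fluoro-4,6-dimethoxyphenyl)-2,6,10-trimethyl-6-(triethylsilyloxy)undec-9-en-4-ol (both C4 epimers)
Product: 13 2-[(4R,5S,6R)-5-ethenyl-2,6,10-trimethyl-6-(triethylsilyloxy)undec-9-en-4-yl]-1-fluoro-3,5-dimethoxybenzene
Conditions: Et3SiH (10 equiv), CF3CO2H (3 equiv), CH2Cl2, −40 °C; aq. NaHCO3
Reagents that add atoms: none
Why: Ionic hydrogenation of a tertiary benzylic alcohol through a cation stabilised by the ortho and para methoxy groups; 1,3-allylic strain with the ortho substituent of the coplanar aryl ring should hold the neighbouring C–H in the cation plane, so the silane attacks the face flanked by the vinyl group and not by the quaternary silyloxy carbon, giving (4R). The in-plane C–H is also poorly aligned for loss as a proton, and excess silane should outrun capture of the cation by the remote alkene.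

Step 10
Reactants: 13 2-[(4R,5S,6R)-5-ethenyl-2,6,10-trimethyl-6-(triethylsilyloxy)undec-9-en-4-yl]-1-fluoro-3,5-dimethoxybenzene
Product: 14 1,5-dibromo-3-[(4R,5S,6R)-5-ethenyl-2,6,10-trimethyl-6-(triethylsilyloxy)undec-9-en-4-yl]-2-fluoro-4,6-dimethoxybenzene
Conditions: NBS (2.1 equiv), MeCN, 0 °C → rt, dark
Reagents that add atoms: N-bromosuccinimide, O=C1CCC(=O)N1Br
Why: Electrophilic bromination at the two remaining arene positions, each ortho or para to both methoxy groups, should be faster than any reaction of NBS with the isolated alkenes in a dry polar solvent without light.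

Step 11
Reactants: 14 1,5-dibromo-3-[(4R,5S,6R)-5-ethenyl-2,6,10-trimethyl-6-(triethylsilyloxy)undec-9-en-4-yl]-2-fluoro-4,6-dimethoxybenzene
Product: 16 5-[(4R,5S,6R)-5-ethenyl-2,6,10-trimethyl-6-(triethylsilyloxy)undec-9-en-4-yl]-4-fluoro-2,6-dimethoxybenzene-1,3-dicarbaldehyde, via dilithioarene 15 (not isolated)
Conditions: t-BuLi (4.2 equiv), Et2O–THF, −78 °C; DMF, −78 → 0 °C; aq. NH4Cl
Reagents that add atoms: N,N-dimethylformamide, CN(C)C=O
Why: Double bromine–lithium exchange and formylation; both aryllithium sites are flanked by coordinating substituents, and at −78 °C the one ortho to fluorine should not lose LiF before DMF is added.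

Step 12
Reactants: 16 5-[(4R,5S,6R)-5-ethenyl-2,6,10-trimethyl-6-(triethylsilyloxy)undec-9-en-4-yl]-4-fluoro-2,6-dimethoxybenzene-1,3-dicarbaldehyde
Product: 18 (2R,3S,4R)-3-ethenyl-5,7-dimethoxy-2-methyl-2-(4-methylpent-3-en-1-yl)-4-(2-methylpropyl)-3,4-dihydro-2H-chromene-6,8-dicarbaldehyde, via ammonium alkoxide 17 (not isolated)
Conditions: Bu4NF (1.2 equiv, dried over 4 Å molecular sieves), THF, 0 °C → rt
Reagents that add atoms: none
Why: Fluoride removes the tertiary silyl group and the alkoxide closes the pyran by intramolecular SNAr at the fluorine-bearing carbon, activated by one ortho and one para formyl group; the aryl C–O bond is the one formed, so C2 keeps its configuration.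

Step 13
Reactants: 18 (2R,3S,4R)-3-ethenyl-5,7-dimethoxy-2-methyl-2-(4-methylpent-3-en-1-yl)-4-(2-methylpropyl)-3,4-dihydro-2H-chromene-6,8-dicarbaldehyde
Product: 19 2,2′-[(2R,3S,4R)-3-ethenyl-5,7-dimethoxy-2-methyl-2-(4-methylpent-3-en-1-yl)-4-(2-methylpropyl)-3,4-dihydro-2H-chromene-6,8-diyl]bis(1,3-dioxolane)
Conditions: Me3SiOCH2CH2OSiMe3 (4 equiv), Me3SiOTf (10 mol%), CH2Cl2, −78 → −20 °C; pyridine
Reagents that add atoms: 1,2-bis(trimethylsilyloxy)ethane, C[Si](C)(C)OCCO[Si](C)(C)C
Why: Acetalisation with the bis-silyl ether of the diol under silyl triflate catalysis proceeds at low temperature even on hindered, electron-rich aldehydes; the acetals mask the formyl groups against acetylide, butyllithium and the borane.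

Step 14
Reactants: 19 2,2′-[(2R,3S,4R)-3-ethenyl-5,7-dimethoxy-2-methyl-2-(4-methylpent-3-en-1-yl)-4-(2-methylpropyl)-3,4-dihydro-2H-chromene-6,8-diyl]bis(1,3-dioxolane)
Product: 20 2,2′-[(2R,3S,4R)-2-{2-[(2R)-3,3-dimethyloxiran-2-yl]ethyl}-3-ethenyl-5,7-dimethoxy-2-methyl-4-(2-methylpropyl)-3,4-dihydro-2H-chromene-6,8-diyl]bis(1,3-dioxolane)
Conditions: D-fructose-derived Shi ketone (30 mol%), KHSO5 (as Oxone), K2CO3, Bu4NHSO4, MeCN–CH2(OMe)2–aq. Na2B4O7 buffer (pH 10.5), 0 °C
Reagents that add atoms: potassium hydrogen peroxymonosulfate, OOS(=O)(=O)[O-].[K+]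
Why: Shi epoxidation; the chiral dioxirane reacts with the electron-rich trisubstituted alkene far faster than with the monosubstituted vinyl group and, through the spiro transition state, should give the (R) epoxide under reagent control, independent of the distant stereocentres.

Step 15
Reactants: 20 2,2′-[(2R,3S,4R)-2-{2-[(2R)-3,3-dimethyloxiran-2-yl]ethyl}-3-ethenyl-5,7-dimethoxy-2-methyl-4-(2-methylpropyl)-3,4-dihydro-2H-chromene-6,8-diyl]bis(1,3-dioxolane)
Product: 21 (3R)-3-{2-[(2R,3S,4R)-6,8-di(1,3-dioxolan-2-yl)-3-ethenyl-5,7-dimethoxy-2-methyl-4-(2-methylpropyl)-3,4-dihydro-2H-chromen-2-yl]ethyl}-2-methylpent-4-yn-2-ol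
Conditions: HC≡CLi·H2NCH2CH2NH2 (5 equiv), DMSO, rt → 40 °C; aq. NH4Cl
Reagents that add atoms: lithium acetylide–ethylenediamine complex, [Li]C#C.NCCN
Why: SN2 opening of the trisubstituted epoxide by acetylide at the secondary carbon, with inversion, sets C6′ and releases the tertiary alcohol in the same step.

Step 16
Reactants: 21 (3R)-3-{2-[(2R,3S,4R)-6,8-di(1,3-dioxolan-2-yl)-3-ethenyl-5,7-dimethoxy-2-methyl-4-(2-methylpropyl)-3,4-dihydro-2H-chromen-2-yl]ethyl}-2-methylpent-4-yn-2-ol
Product: 22 triethyl{[(3R)-3-{2-[(2R,3S,4R)-6,8-di(1,3-dioxolan-2-yl)-3-ethenyl-5,7-dimethoxy-2-methyl-4-(2-methylpropyl)-3,4-dihydro-2H-chromen-2-yl]ethyl}-2-methylpent-4-yn-2-yl]oxy}silane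
Conditions: Et3SiCl (3 equiv), imidazole, DMAP (cat.), DMF, 40 °C
Reagents that add atoms: chlorotriethylsilane, CC[Si](Cl)(CC)CC
Why: Silylation of a tertiary dimethylcarbinol with the silyl chloride under nucleophilic catalysis; the basic medium spares the acid-labile aryl acetals, which a silyl triflate could open.

Step 17
Reactants: 22 triethyl{[(3R)-3-{2-[(2R,3S,4R)-6,8-di(1,3-dioxolan-2-yl)-3-ethenyl-5,7-dimethoxy-2-methyl-4-(2-methylpropyl)-3,4-dihydro-2H-chromen-2-yl]ethyl}-2-methylpent-4-yn-2-yl]oxy}silane; 23 N-methoxy-N-methylacetamide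
Product: 25 (5R)-5-{2-[(2R,3S,4R)-6,8-di(1,3-dioxolan-2-yl)-3-ethenyl-5,7-dimethoxy-2-methyl-4-(2-methylpropyl)-3,4-dihydro-2H-chromen-2-yl]ethyl}-6-methyl-6-(triethylsilyloxy)hept-3-yn-2-one, via lithium acetylide 24 (not isolated)
Conditions: n-BuLi (1.05 equiv), THF, −78 °C; 23, −78 → 0 °C; aq. NH4Cl
Reagents that add atoms: none
Why: Deprotonation of the terminal alkyne and acylation with the Weinreb amide; the chelated tetrahedral adduct prevents a second addition.

Step 18
Reactants: 25 (5R)-5-{2-[(2R,3S,4R)-6,8-di(1,3-dioxolan-2-yl)-3-ethenyl-5,7-dimethoxy-2-methyl-4-(2-methylpropyl)-3,4-dihydro-2H-chromen-2-yl]ethyl}-6-methyl-6-(triethylsilyloxy)hept-3-yn-2-one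
Product: 26 (3Z,5R)-5-{2-[(2R,3S,4R)-6,8-di(1,3-dioxolan-2-yl)-3-ethenyl-5,7-dimethoxy-2-methyl-4-(2-methylpropyl)-3,4-dihydro-2H-chromen-2-yl]ethyl}-6-methyl-6-(triethylsilyloxy)hept-3-en-2-one
Conditions: H2 (1 atm), Pd/CaCO3 poisoned with Pb(OAc)2 (Lindlar catalyst), quinoline, EtOAc, 0 °C, stopped after one equivalent of H2
Reagents that add atoms: none
Why: Lindlar semi-hydrogenation adds hydrogen syn to the activated alkyne and gives the cis enone; the poisoned catalyst and controlled uptake should leave the hindered vinyl group untouched.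

Step 19
Reactants: 26 (3Z,5R)-5-{2-[(2R,3S,4R)-6,8-di(1,3-dioxolan-2-yl)-3-ethenyl-5,7-dimethoxy-2-methyl-4-(2-methylpropyl)-3,4-dihydro-2H-chromen-2-yl]ethyl}-6-methyl-6-(triethylsilyloxy)hept-3-en-2-one
Product: 28 (3Z,5R)-5-{2-[(2R,3S,4R)-6,8-di(1,3-dioxolan-2-yl)-3-ethenyl-5,7-dimethoxy-2-methyl-4-(2-methylpropyl)-3,4-dihydro-2H-chromen-2-yl]ethyl}-6-methyl-6-(triethylsilyloxy)hepta-1,3-dien-2-yl trifluoromethanesulfonate, via potassium dienolate 27 (not isolated)
Conditions: KN(SiMe3)2 (1.1 equiv), THF, −78 °C; PhNTf2, −78 °C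
Reagents that add atoms: N-phenylbis(trifluoromethanesulfonimide), O=S(=O)(N(c1ccccc1)S(=O)(=O)C(F)(F)F)C(F)(F)F
Why: Kinetic deprotonation by a hindered amide base takes the unhindered methyl protons and not the tertiary γ-proton, giving the cross-conjugated dienolate; O-sulfonylation then gives the 2-triflyloxy-1,3-diene with the cis alkene unchanged.

Step 20
Reactants: 28 (3Z,5R)-5-{2-[(2R,3S,4R)-6,8-di(1,3-dioxolan-2-yl)-3-ethenyl-5,7-dimethoxy-2-methyl-4-(2-methylpropyl)-3,4-dihydro-2H-chromen-2-yl]ethyl}-6-methyl-6-(triethylsilyloxy)hepta-1,3-dien-2-yl trifluoromethanesulfonate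
Product: 30 O-triethylsilyl di-O-methyl bis(1,3-dioxolane) derivative of 33 with the ten-membered ring closed, via alkylborane 29 (not isolated)
Conditions: 9-BBN (2 equiv), THF, 0 °C → rt; then slow addition to PdCl2(dppf) (20 mol%), AsPh3 (40 mol%), Cs2CO3 (3 equiv), DMF–THF–H2O, 45 °C, final concentration about 1 mM
Reagents that add atoms: none
Why: The bulky dialkylborane adds anti-Markovnikov to the monosubstituted vinyl group on C3 only, since the 1,1-disubstituted alkene of the diene is deactivated by the triflate oxygen and the cis alkene is hindered. Zerovalent palladium, formed from PdCl2(dppf), then inserts into the C3′–O bond of the dienyl triflate with retention of the diene geometry. The base-activated borate transfers its primary alkyl group C2′ to palladium, and reductive elimination forms the C2′–C3′ bond. The closest known reaction type is the macrocyclising B-alkyl Suzuki–Miyaura coupling of B-alkyl-9-borabicyclononanes with alkenyl triflates or iodides, for which ten-membered carbocycles are rare. The ring is closed by reductive elimination from an eleven-membered palladacycle, with the new bond exocyclic to the diene so that the methylene stays outside the ring. No stereocentre is formed, and the cis C4′=C5′ bond set in step 18 is not touched. The step needs site-selective hydroboration and intramolecular rather than intermolecular coupling; the first rests on the steric and electronic difference between the alkenes, the second on slow addition at high dilution. The wide bite angle of dppf together with AsPh3 should favour reductive elimination over β-hydride elimination, and the two arms sit on adjacent carbons of the rigid chroman, which holds the reacting ends close.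

Step 21
Reactants: 30 O-triethylsilyl di-O-methyl bis(1,3-dioxolane) derivative of 33 with the ten-membered ring closed
Product: 31 O-triethylsilyl di-O-methyl ether of 33 with free formyl groups at C6 and C8
Conditions: PPTS (cat.), acetone–H2O (10:1), rt
Reagents that add atoms: water, O
Why: Acid-catalysed acetal hydrolysis; acetals on so electron-rich an arene ionise under very mild acid, so the diene and the tertiary silyl ether should survive.

Step 22
Reactants: 31 O-triethylsilyl di-O-methyl ether of 33 with free formyl groups at C6 and C8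
Product: 32 O-triethylsilyl ether of 33
Conditions: MgI2·OEt2 (6 equiv), toluene–Et2O, 50 °C; dilute aq. HCl
Reagents that add atoms: none
Why: Magnesium chelated between a formyl oxygen and the neighbouring methoxy oxygen activates the O–CH3 bond for SN2 attack by iodide; both methoxy groups have an ortho formyl group, whereas the tertiary chroman ether cannot be cleaved by SN2.

Step 23
Reactants: 32 O-triethylsilyl ether of 33
Product: 33 CNP0479784.1
Conditions: HF·pyridine, pyridine, THF, 0 °C → rt
Reagents that add atoms: none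
Why: Fluoride-driven Si–O cleavage under buffered conditions frees the tertiary alcohol last, after the Lewis-acid step, without stressing the diene.

## Compound list

1 | geraniol, (2E)-3,7-dimethylocta-2,6-dien-1-ol | CC(C)=CCC/C(C)=C/CO | starting material
2 | [(2R,3R)-3-methyl-3-(4-methylpent-3-en-1-yl)oxiran-2-yl]methanol | CC(C)=CCC[C@@]1(C)O[C@@H]1CO | intermediate
3 | (2S,3R)-2-ethenyl-3,7-dimethyloct-6-ene-1,3-diol | CC(C)=CCC[C@@](C)(O)[C@@H](C=C)CO | intermediate
4 | (2S,3R)-2-ethenyl-3,7-dimethyl-1,3-bis(triethylsilyloxy)oct-6-ene | CC(C)=CCC[C@@](C)(O[Si](CC)(CC)CC)[C@@H](C=C)CO[Si](CC)(CC)CC | intermediate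
5 | (2R,3R)-2-ethenyl-3,7-dimethyl-3-(triethylsilyloxy)oct-6-enal | CC(C)=CCC[C@@](C)(O[Si](CC)(CC)CC)[C@@H](C=C)C=O | intermediate
6 | (5S,6R)-5-ethenyl-2,6,10-trimethyl-6-(triethylsilyloxy)undec-9-en-4-ol (both C4 epimers) | CC(C)=CCC[C@@](C)(O[Si](CC)(CC)CC)[C@@H](C=C)C(O)CC(C)C | intermediate
7 | (5R,6R)-5-ethenyl-2,6,10-trimethyl-6-(triethylsilyloxy)undec-9-en-4-one | CC(C)=CCC[C@@](C)(O[Si](CC)(CC)CC)[C@@H](C=C)C(=O)CC(C)C | intermediate
8 | 1-fluoro-3,5-dimethoxybenzene | COc1cc(F)cc(OC)c1 | starting material
9 | 2-bromo-1-fluoro-3,5-dimethoxybenzene | COc1cc(F)c(Br)c(OC)c1 | intermediate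
10 | (2-fluoro-4,6-dimethoxyphenyl)lithium | COc1cc(F)c([Li])c(OC)c1 | intermediate
11 | dichloro(2-fluoro-4,6-dimethoxyphenyl)cerium | COc1cc(F)c([Ce](Cl)Cl)c(OC)c1 | intermediate
12 | (5S,6R)-5-ethenyl-4-(2-fluoro-4,6-dimethoxyphenyl)-2,6,10-trimethyl-6-(triethylsilyloxy)undec-9-en-4-ol (both C4 epimers) | CC(C)=CCC[C@@](C)(O[Si](CC)(CC)CC)[C@@H](C=C)C(O)(CC(C)C)c1c(F)cc(OC)cc1OC | intermediate
13 | 2-[(4R,5S,6R)-5-ethenyl-2,6,10-trimethyl-6-(triethylsilyloxy)undec-9-en-4-yl]-1-fluoro-3,5-dimethoxybenzene | CC(C)=CCC[C@@](C)(O[Si](CC)(CC)CC)[C@@H](C=C)[C@@H](CC(C)C)c1c(F)cc(OC)cc1OC | intermediate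
14 | 1,5-dibromo-3-[(4R,5S,6R)-5-ethenyl-2,6,10-trimethyl-6-(triethylsilyloxy)undec-9-en-4-yl]-2-fluoro-4,6-dimethoxybenzene | CC(C)=CCC[C@@](C)(O[Si](CC)(CC)CC)[C@@H](C=C)[C@@H](CC(C)C)c1c(F)c(Br)c(OC)c(Br)c1OC | intermediate
15 | 1,5-dilithio analogue of 14 (lithium in place of both bromine atoms) | CC(C)=CCC[C@@](C)(O[Si](CC)(CC)CC)[C@@H](C=C)[C@@H](CC(C)C)c1c(F)c([Li])c(OC)c([Li])c1OC | intermediate
16 | 5-[(4R,5S,6R)-5-ethenyl-2,6,10-trimethyl-6-(triethylsilyloxy)undec-9-en-4-yl]-4-fluoro-2,6-dimethoxybenzene-1,3-dicarbaldehyde | CC(C)=CCC[C@@](C)(O[Si](CC)(CC)CC)[C@@H](C=C)[C@@H](CC(C)C)c1c(F)c(C=O)c(OC)c(C=O)c1OC | intermediate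
17 | tetrabutylammonium alkoxide of desilylated 16 | CC(C)=CCC[C@@](C)([O-])[C@@H](C=C)[C@@H](CC(C)C)c1c(F)c(C=O)c(OC)c(C=O)c1OC.CCCC[N+](CCCC)(CCCC)CCCC | intermediate
18 | (2R,3S,4R)-3-ethenyl-5,7-dimethoxy-2-methyl-2-(4-methylpent-3-en-1-yl)-4-(2-methylpropyl)-3,4-dihydro-2H-chromene-6,8-dicarbaldehyde | CC(C)=CCC[C@@]1(C)Oc2c(C=O)c(OC)c(C=O)c(OC)c2[C@H](CC(C)C)[C@@H]1C=C | intermediate
19 | 2,2′-[(2R,3S,4R)-3-ethenyl-5,7-dimethoxy-2-methyl-2-(4-methylpent-3-en-1-yl)-4-(2-methylpropyl)-3,4-dihydro-2H-chromene-6,8-diyl]bis(1,3-dioxolane) | CC(C)=CCC[C@@]1(C)Oc2c(C3OCCO3)c(OC)c(C3OCCO3)c(OC)c2[C@H](CC(C)C)[C@@H]1C=C | intermediate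
20 | 2,2′-[(2R,3S,4R)-2-{2-[(2R)-3,3-dimethyloxiran-2-yl]ethyl}-3-ethenyl-5,7-dimethoxy-2-methyl-4-(2-methylpropyl)-3,4-dihydro-2H-chromene-6,8-diyl]bis(1,3-dioxolane) | CC1(C)O[C@@H]1CC[C@@]2(C)Oc3c(C4OCCO4)c(OC)c(C4OCCO4)c(OC)c3[C@H](CC(C)C)[C@@H]2C=C | intermediate
21 | (3R)-3-{2-[(2R,3S,4R)-6,8-di(1,3-dioxolan-2-yl)-3-ethenyl-5,7-dimethoxy-2-methyl-4-(2-methylpropyl)-3,4-dihydro-2H-chromen-2-yl]ethyl}-2-methylpent-4-yn-2-ol | C#C[C@H](C(C)(C)O)CC[C@@]2(C)Oc3c(C4OCCO4)c(OC)c(C4OCCO4)c(OC)c3[C@H](CC(C)C)[C@@H]2C=C | intermediate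
22 | triethylsilyl ether of 21 | C#C[C@H](C(C)(C)O[Si](CC)(CC)CC)CC[C@@]2(C)Oc3c(C4OCCO4)c(OC)c(C4OCCO4)c(OC)c3[C@H](CC(C)C)[C@@H]2C=C | intermediate
23 | N-methoxy-N-methylacetamide | CON(C)C(C)=O | starting material
24 | lithium acetylide of 22 | [Li]C#C[C@H](C(C)(C)O[Si](CC)(CC)CC)CC[C@@]2(C)Oc3c(C4OCCO4)c(OC)c(C4OCCO4)c(OC)c3[C@H](CC(C)C)[C@@H]2C=C | intermediate
25 | (5R)-5-{2-[(2R,3S,4R)-6,8-di(1,3-dioxolan-2-yl)-3-ethenyl-5,7-dimethoxy-2-methyl-4-(2-methylpropyl)-3,4-dihydro-2H-chromen-2-yl]ethyl}-6-methyl-6-(triethylsilyloxy)hept-3-yn-2-one | CC(=O)C#C[C@H](C(C)(C)O[Si](CC)(CC)CC)CC[C@@]2(C)Oc3c(C4OCCO4)c(OC)c(C4OCCO4)c(OC)c3[C@H](CC(C)C)[C@@H]2C=C | intermediate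
26 | (3Z,5R)-enone corresponding to 25 (hept-3-en-2-one) | CC(=O)/C=C\[C@H](C(C)(C)O[Si](CC)(CC)CC)CC[C@@]2(C)Oc3c(C4OCCO4)c(OC)c(C4OCCO4)c(OC)c3[C@H](CC(C)C)[C@@H]2C=C | intermediate
27 | potassium (3Z,5R)-hepta-1,3-dien-2-olate derived from 26 | C=C(O[K])/C=C\[C@H](C(C)(C)O[Si](CC)(CC)CC)CC[C@@]2(C)Oc3c(C4OCCO4)c(OC)c(C4OCCO4)c(OC)c3[C@H](CC(C)C)[C@@H]2C=C | intermediate
28 | (3Z,5R)-5-{2-[(2R,3S,4R)-6,8-di(1,3-dioxolan-2-yl)-3-ethenyl-5,7-dimethoxy-2-methyl-4-(2-methylpropyl)-3,4-dihydro-2H-chromen-2-yl]ethyl}-6-methyl-6-(triethylsilyloxy)hepta-1,3-dien-2-yl trifluoromethanesulfonate | C=C(OS(=O)(=O)C(F)(F)F)/C=C\[C@H](C(C)(C)O[Si](CC)(CC)CC)CC[C@@]2(C)Oc3c(C4OCCO4)c(OC)c(C4OCCO4)c(OC)c3[C@H](CC(C)C)[C@@H]2C=C | intermediate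
29 | B-alkyl-9-borabicyclo[3.3.1]nonane from 28, boron on the terminal carbon of the former C3 vinyl group | C=C(OS(=O)(=O)C(F)(F)F)/C=C\[C@H](C(C)(C)O[Si](CC)(CC)CC)CC[C@@]2(C)Oc3c(C4OCCO4)c(OC)c(C4OCCO4)c(OC)c3[C@H](CC(C)C)[C@@H]2CCB5C6CCCC5CCC6 | intermediate
30 | O-triethylsilyl di-O-methyl bis(1,3-dioxolane) derivative of 33 with the ten-membered ring closed | C=C1/C=C\[C@H](C(C)(C)O[Si](CC)(CC)CC)CC[C@@]2(C)Oc3c(C4OCCO4)c(OC)c(C4OCCO4)c(OC)c3[C@H](CC(C)C)[C@@H]2CC1 | intermediate
31 | O-triethylsilyl di-O-methyl ether of 33 with free formyl groups at C6 and C8 | C=C1/C=C\[C@H](C(C)(C)O[Si](CC)(CC)CC)CC[C@@]2(C)Oc3c(C=O)c(OC)c(C=O)c(OC)c3[C@H](CC(C)C)[C@@H]2CC1 | intermediate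
32 | O-triethylsilyl ether of 33 | C=C1/C=C\[C@H](C(C)(C)O[Si](CC)(CC)CC)CC[C@@]2(C)Oc3c(C=O)c(O)c(C=O)c(O)c3[C@H](CC(C)C)[C@@H]2CC1 | intermediate
33 | CNP0479784.1, the (2R,3S,4R)-5,7-dihydroxy-2-methyl-4-(2-methylpropyl)chroman-6,8-dicarbaldehyde whose C2 and C3 are bridged by C8′H2–C7′H2–C6′H[(R), C(CH3)2OH]–C5′H=C4′H (Z)–C3′(=CH2)–C2′H2–C1′H2 | C=C1/C=C\[C@H](C(C)(C)O)CC[C@@]2(C)Oc3c(C=O)c(O)c(C=O)c(O)c3[C@H](CC(C)C)[C@@H]2CC1 | target

## Step count and least certain steps

The route has 23 steps in all. The longest linear sequence is 22 steps from geraniol 1 (steps 1–6 and 8–23); step 7 prepares the arene 9.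

**Step 20 (key step).** The most likely failure is slow transmetalation or slow reductive elimination in the strained medium ring. Protodeboronation, β-hydride elimination, hydrolysis of the dienyl triflate and intermolecular coupling would then take over. The fallback sets out from 28 and returns at 30, and separates hydrometalation from coupling. Hydroboration of 28 and oxidation with NaBO3 would give the primary alcohol F1. Iodine, PPh3 and imidazole would convert it into the primary iodide F2. Zinc insertion (Zn, LiCl, THF) would give the alkylzinc iodide F3, which would be cyclised at high dilution by an intramolecular Negishi coupling (Pd(OAc)2, SPhos) to 30, without base or water.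

**Step 9.** Facial discrimination may be poor if the congested aryl ring twists out of the cation plane. The cation may also lose the neighbouring proton or be captured by the trisubstituted alkene. The fallback sets out from 12 and returns at 13 and avoids the cation. The tertiary alkoxide of 12 (KN(SiMe3)2) would be acylated with methyl chlorooxoacetate to the methyl oxalate F4. Barton–McCombie-type reduction with Bu3SnH and AIBN would then proceed through the benzylic radical, which is subject to the same allylic strain, to 13.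

**Step 8.** The aryl metal may enolise the hindered ketone instead of adding to it, which would return the ketone and epimerise the α-vinyl centre. The fallback sets out from 7 and returns at 13, and makes the aryl–C4 bond by cross-coupling. Kinetic enolisation towards the isobutyl methylene and trapping with PhNTf2 would give the enol triflate F5. Negishi coupling with the arylzinc chloride F6 (from 10 and ZnCl2) would give the trisubstituted styrene F7. Ionic hydrogenation of F7 (Et3SiH, CF3CO2H) passes through the same benzylic cation as step 9 and would give 13.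

**Step 15.** SN2 attack at the hindered secondary epoxide carbon may be slow, so that base-induced isomerisation of the epoxide to an allylic alcohol competes. The fallback sets out from 20 and returns at 22, and uses a softer, less basic carbon nucleophile. 2-Lithio-1,3-dithiane would open the epoxide to the dithianyl carbinol F8. Silylation as in step 16 would give the silyl ether F9. Unmasking with MeI and CaCO3 in aqueous MeCN would give the aldehyde F10, and Ohira–Bestmann homologation would give 22.

**Step 18.** Over-reduction of the vinyl group or of the enone, and cis-to-trans isomerisation of the sensitive enone on the catalyst or during isolation, are the risks. The fallback sets out from 22 and returns at 26, and hydrogenates at the more robust alcohol level. The lithium acetylide 24 would be added to acetaldehyde to give the propargylic alcohol F11. Lindlar reduction would give the cis allylic alcohol F12, and Dess–Martin oxidation would give 26.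

**Step 22.** At the temperature needed for the second demethylation, Lewis-acid-induced ionisation of the tertiary chroman ether O1–C2 or of the allylic system may compete. The fallback sets out from 31 and returns at 32. It replaces Lewis-acid activation by SN2 dealkylation with a soft anion (NaSEt, DMF, warm), which makes no new compound (F0).

## Further compounds

F1 | step 20 | primary alcohol from hydroboration–oxidation of the C3 vinyl group of 28 | C=C(OS(=O)(=O)C(F)(F)F)/C=C\[C@H](C(C)(C)O[Si](CC)(CC)CC)CC[C@@]2(C)Oc3c(C4OCCO4)c(OC)c(C4OCCO4)c(OC)c3[C@H](CC(C)C)[C@@H]2CCO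
F2 | step 20 | primary iodide from F1 | C=C(OS(=O)(=O)C(F)(F)F)/C=C\[C@H](C(C)(C)O[Si](CC)(CC)CC)CC[C@@]2(C)Oc3c(C4OCCO4)c(OC)c(C4OCCO4)c(OC)c3[C@H](CC(C)C)[C@@H]2CCI
F3 | step 20 | alkylzinc iodide from F2 | C=C(OS(=O)(=O)C(F)(F)F)/C=C\[C@H](C(C)(C)O[Si](CC)(CC)CC)CC[C@@]2(C)Oc3c(C4OCCO4)c(OC)c(C4OCCO4)c(OC)c3[C@H](CC(C)C)[C@@H]2CC[Zn]I
F4 | step 9 | methyl oxalate of 12 (both C4 epimers) | CC(C)=CCC[C@@](C)(O[Si](CC)(CC)CC)[C@@H](C=C)C(OC(=O)C(=O)OC)(CC(C)C)c1c(F)cc(OC)cc1OC
F5 | step 8 | enol triflate of 7 towards the isobutyl methylene (E/Z mixture) | CC(C)=CCC[C@@](C)(O[Si](CC)(CC)CC)[C@@H](C=C)C(OS(=O)(=O)C(F)(F)F)=CC(C)C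
F6 | step 8 | (2-fluoro-4,6-dimethoxyphenyl)zinc chloride | COc1cc(F)c([Zn]Cl)c(OC)c1
F7 | step 8 | trisubstituted styrene from F5 and F6 (E/Z mixture) | CC(C)=CCC[C@@](C)(O[Si](CC)(CC)CC)[C@@H](C=C)C(=CC(C)C)c1c(F)cc(OC)cc1OC
F8 | step 15 | dithianyl carbinol from 20 | C1CSC(SC1)[C@H](C(C)(C)O)CC[C@@]2(C)Oc3c(C4OCCO4)c(OC)c(C4OCCO4)c(OC)c3[C@H](CC(C)C)[C@@H]2C=C
F9 | step 15 | triethylsilyl ether of F8 | C1CSC(SC1)[C@H](C(C)(C)O[Si](CC)(CC)CC)CC[C@@]2(C)Oc3c(C4OCCO4)c(OC)c(C4OCCO4)c(OC)c3[C@H](CC(C)C)[C@@H]2C=C
F10 | step 15 | aldehyde from F9 | O=C[C@H](C(C)(C)O[Si](CC)(CC)CC)CC[C@@]2(C)Oc3c(C4OCCO4)c(OC)c(C4OCCO4)c(OC)c3[C@H](CC(C)C)[C@@H]2C=C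
F11 | step 18 | propargylic alcohol from 24 and acetaldehyde (both carbinol epimers) | CC(O)C#C[C@H](C(C)(C)O[Si](CC)(CC)CC)CC[C@@]2(C)Oc3c(C4OCCO4)c(OC)c(C4OCCO4)c(OC)c3[C@H](CC(C)C)[C@@H]2C=C
F12 | step 18 | cis allylic alcohol from F11 (both carbinol epimers) | CC(O)/C=C\[C@H](C(C)(C)O[Si](CC)(CC)CC)CC[C@@]2(C)Oc3c(C4OCCO4)c(OC)c(C4OCCO4)c(OC)c3[C@H](CC(C)C)[C@@H]2C=C
F0 | step 22 | none | none
A1 | alternative 1 | 5,7-dimethoxycoumarin | COc1cc(OC)c2ccc(=O)oc2c1
A2 | alternative 1 | isoprene | C=CC(C)=C
A3 | alternative 1 | cis-1,3-dimethoxy-9-methyl-6a,7,10,10a-tetrahydro-6H-benzo[c]chromen-6-one | O=C1Oc2cc(OC)cc(OC)c2[C@@H]2CC(C)=CC[C@H]12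
A4 | alternative 2 | dimethyl 3-oxopentanedioate | COC(=O)CC(=O)CC(=O)OC
A5 | alternative 2 | methyl 6-methyl-6-(4-methylpent-3-en-1-yl)-4-(2-methylpropyl)-2-oxo-5-[4-(triisopropylsilyl)but-3-yn-1-yl]tetrahydro-2H-pyran-3-carboxylate (ring stereocentres as in A6, ester-bearing carbon undefined) | CC(C)=CCC[C@@]1(C)OC(=O)C(C(=O)OC)[C@H](CC(C)C)[C@@H]1CCC#C[Si](C(C)C)(C(C)C)C(C)C
A6 | alternative 2 | chroman with 5,7-dihydroxy-6,8-bis(methoxycarbonyl) arene | CC(C)=CCC[C@@]2(C)Oc3c(C(=O)OC)c(O)c(C(=O)OC)c(O)c3[C@H](CC(C)C)[C@@H]2CCC#C[Si](C(C)C)(C(C)C)C(C)C
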